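The route rests on opening ring C of the isoflavanone at O1–C2 and at C4–C4a. One operation makes both bonds (and C8a–O1): 3,5-dimethoxybenzyne, released from a silyl triflate, inserts into the C–O bond of a 2-arylacrylic acid that already carries the finished dimethylchromene, and the resulting ortho-acylphenoxide closes ring C by oxa-Michael addition. The step exploits the ortho relation of O1 and the C4 carbonyl on ring A; the methoxy group that becomes C5–OMe, next to C4a, fixes the regiochemistry. C3 is then set by dynamic kinetic transfer hydrogenation and reoxidation, and chelation to C4=O unmasks the 5-hydroxyl.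

Key step: step 7

Assumption: ethyl 2-(tributylstannyl)acrylate 6 is taken as a purchasable reagent; otherwise it follows in one step from ethyl propiolate and Bu3SnH with Pd(PPh3)4.

Step 1
Reactants: 1 4-bromo-3-methoxyphenol; 2 3-methylbut-2-enal
Product: 5 6-bromo-7-methoxy-2,2-dimethyl-2H-chromene, via benzodioxaborin 3 (not isolated), via ortho-quinone methide 4 (not isolated)
Conditions: PhB(OH)2 (1.1 equiv), AcOH (cat.), toluene, reflux, Dean–Stark
Reagents that add atoms: none
Why: Boronic acid templated chromenylation: phenylboronic acid ties phenol and aldehyde together as 3, which delivers the aldehyde carbon to the unhindered ortho position (para to OMe, the other ortho site being flanked by OMe) and fragments on heating to 4, which closes by oxa-6π electrocyclization.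

Step 2
Reactants: 5 6-bromo-7-methoxy-2,2-dimethyl-2H-chromene; 6 ethyl 2-(tributylstannyl)acrylate
Product: 7 ethyl 2-(7-methoxy-2,2-dimethyl-2H-chromen-6-yl)acrylate
Conditions: Pd(P(t-Bu)3)2 (5 mol%), CuI (10 mol%), CsF (2 equiv), DMF, 50 °C
Reagents that add atoms: none
Why: Stille cross-coupling of an α-stannyl acrylate, in which CuI and fluoride speed up transmetalation of the hindered vinylstannane so that ipso coupling should outrun cine substitution.

Step 3
Reactants: 7 ethyl 2-(7-methoxy-2,2-dimethyl-2H-chromen-6-yl)acrylate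
Product: 8 2-(7-methoxy-2,2-dimethyl-2H-chromen-6-yl)acrylic acid
Conditions: LiOH·H2O, THF/H2O, rt; then cold 1 M HCl to pH 3
Reagents that add atoms: lithium hydroxide, [Li+].[OH-]
Why: Saponification of the ethyl ester at room temperature, which neither the chromene nor the 1,1-disubstituted acrylate should suffer from.

Step 4
Reactants: 9 3,5-dimethoxyphenol
Product: 10 3,5-dimethoxyphenyl N-isopropylcarbamate
Conditions: i-PrNCO, Et3N (cat.), CH2Cl2, rt
Reagents that add atoms: isopropyl isocyanate, CC(C)N=C=O
Why: Base-catalysed addition of the phenol to the isocyanate (carbamoylation) installs a strong ortho-directing group that can be removed later under mild conditions.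

Step 5
Reactants: 10 3,5-dimethoxyphenyl N-isopropylcarbamate
Product: 13 3,5-dimethoxy-2-(trimethylsilyl)phenyl N-isopropylcarbamate, via N-silyl carbamate 11 (not isolated), via N-silyl ortho-silyl carbamate 12 (not isolated)
Conditions: TBSOTf, TMEDA, Et2O, 0 °C to rt; n-BuLi, TMEDA, −78 °C; TMSCl, −78 °C to rt; aqueous NaHSO4 work-up
Reagents that add atoms: chlorotrimethylsilane, C[Si](C)(C)Cl
Why: Directed ortho-metalation: N-silylation in the flask masks the N–H, the carbamate and the neighbouring methoxy group together direct lithiation to C2 (identical with C6 by symmetry, and favoured over C4 between the two weaker methoxy directors), the aryllithium is silylated, and the N-silyl group falls off on acidic work-up.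

Step 6
Reactants: 13 3,5-dimethoxy-2-(trimethylsilyl)phenyl N-isopropylcarbamate
Product: 15 3,5-dimethoxy-2-(trimethylsilyl)phenyl trifluoromethanesulfonate, via silyl phenol 14 (not isolated)
Conditions: DBU, Et2NH, MeCN, 40 °C; then PhNTf2, rt
Reagents that add atoms: N-phenylbis(trifluoromethanesulfonimide), O=S(=O)(N(c1ccccc1)S(=O)(=O)C(F)(F)F)C(F)(F)F
Why: E1cB cleavage of the N-monosubstituted carbamate (the isocyanate is trapped by Et2NH) followed by O-triflation of the phenoxide in the same flask gives the ortho-silylaryl triflate aryne precursor.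

Step 7
Reactants: 8 2-(7-methoxy-2,2-dimethyl-2H-chromen-6-yl)acrylic acid; 15 3,5-dimethoxy-2-(trimethylsilyl)phenyl trifluoromethanesulfonate
Product: 18 rac-5,7-dimethoxy-3-(7-methoxy-2,2-dimethyl-2H-chromen-6-yl)chroman-4-one, via 3,5-dimethoxybenzyne 16 (not isolated), via hydroxyaryl vinyl ketone 17 (not isolated)
Conditions: CsF (4 equiv), THF, 125 °C, sealed tube (15 in 1.5-fold excess)
Reagents that add atoms: none
Why: Fluoride removes the silyl group of 15 with loss of triflate to give aryne 16; the cesium carboxylate of 8 adds through oxygen to the aryne carbon remote from the flanking methoxy group (C8a–O1), the aryl anion formed next to that methoxy group attacks the ester carbonyl, collapse of the four-membered adduct shifts the acyl group from O to C (C4–C4a) and frees phenoxide 17, which adds to the β-carbon of the α-aryl enone (O1–C2) before the enolate is protonated. The closest known reaction type is the intermolecular C–O insertion of arynes into carboxylic acids, which with α,β-unsaturated acids is known to run on to 4-chromanones. Ring C is closed by a 6-endo-trig oxa-Michael addition. C3 arises by unselective protonation of an enolate under basic conditions, so 18 is racemic by design and its configuration is set in step 8. The step needs regioselective addition to the unsymmetrical aryne, which the methoxy group next to the triple bond secures by its inductive and distortion effect, and chemoselectivity for the carboxylate over the two styrene-type double bonds, which the much higher nucleophilicity of the carboxylate and the intramolecular acyl shift should secure.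

Step 8
Reactants: 18 rac-5,7-dimethoxy-3-(7-methoxy-2,2-dimethyl-2H-chromen-6-yl)chroman-4-one
Product: 19 (3S,4S)-5,7-dimethoxy-3-(7-methoxy-2,2-dimethyl-2H-chromen-6-yl)chroman-4-ol (cis)
Conditions: RuCl[(S,S)-TsDPEN](p-cymene) (3 mol%), HCO2H, Et3N (in excess over HCO2H), EtOAc, 40 °C
Reagents that add atoms: none
Why: Noyori–Ikariya asymmetric transfer hydrogenation with dynamic kinetic resolution: Et3N keeps the C3 epimers of the α-aryl ketone in fast equilibrium, the (S,S) catalyst should deliver hydride to the carbonyl face that gives the (4S) carbinol (aryl ketone model), and only the (3S) ketone offers that face anti to its C3 aryl group, so the cis (3S,4S) alcohol should result.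

Step 9
Reactants: 19 (3S,4S)-5,7-dimethoxy-3-(7-methoxy-2,2-dimethyl-2H-chromen-6-yl)chroman-4-ol
Product: 20 (3S)-5,7-dimethoxy-3-(7-methoxy-2,2-dimethyl-2H-chromen-6-yl)chroman-4-one
Conditions: Dess–Martin periodinane, NaHCO3, CH2Cl2, 0 °C to rt
Reagents that add atoms: none
Why: Dess–Martin oxidation removes the auxiliary C4 stereocenter under buffered, non-enolizing conditions, so the C3 configuration set in step 8 should be kept.

Step 10
Reactants: 20 (3S)-5,7-dimethoxy-3-(7-methoxy-2,2-dimethyl-2H-chromen-6-yl)chroman-4-one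
Product: 21 (3S)-5-hydroxy-7-methoxy-3-(7-methoxy-2,2-dimethyl-2H-chromen-6-yl)chroman-4-one (CNP0310096.1)
Conditions: BCl3 (1.2 equiv), CH2Cl2, −78 °C to −40 °C; cold pH 7 phosphate buffer
Reagents that add atoms: none
Why: Chelation-controlled ether cleavage: BCl3 is held in a six-membered chelate between C4=O and the peri 5-OMe, chloride removes that methyl group by SN2, and the unchelated 7-OMe, 2'-OMe and chromene ether should stay intact at low temperature and without an amine base that could enolize C3.

Compound list
1 | 4-bromo-3-methoxyphenol | COc1cc(O)ccc1Br | starting material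
2 | 3-methylbut-2-enal | CC(C)=CC=O | starting material
3 | 6-bromo-7-methoxy-4-(2-methylprop-1-enyl)-2-phenyl-4H-1,3,2-benzodioxaborin | COc1cc2OB(c3ccccc3)OC(C=C(C)C)c2cc1Br | intermediate (not isolated)
4 | 4-bromo-3-methoxy-6-(3-methylbut-2-enylidene)cyclohexa-2,4-dien-1-one | O=C1C=C(OC)C(Br)=CC1=CC=C(C)C | intermediate (not isolated)
5 | 6-bromo-7-methoxy-2,2-dimethyl-2H-chromene | COc1cc2OC(C)(C)C=Cc2cc1Br | intermediate
6 | ethyl 2-(tributylstannyl)acrylate | C=C(C(=O)OCC)[Sn](CCCC)(CCCC)CCCC | starting material
7 | ethyl 2-(7-methoxy-2,2-dimethyl-2H-chromen-6-yl)acrylate | CCOC(=O)C(=C)c1cc2C=CC(C)(C)Oc2cc1OC | intermediate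
8 | 2-(7-methoxy-2,2-dimethyl-2H-chromen-6-yl)acrylic acid | OC(=O)C(=C)c1cc2C=CC(C)(C)Oc2cc1OC | intermediate
9 | 3,5-dimethoxyphenol | COc1cc(O)cc(OC)c1 | starting material
10 | 3,5-dimethoxyphenyl N-isopropylcarbamate | COc1cc(OC)cc(OC(=O)NC(C)C)c1 | intermediate
11 | 3,5-dimethoxyphenyl N-(tert-butyldimethylsilyl)-N-isopropylcarbamate | COc1cc(OC)cc(OC(=O)N(C(C)C)[Si](C)(C)C(C)(C)C)c1 | intermediate (not isolated)
12 | 3,5-dimethoxy-2-(trimethylsilyl)phenyl N-(tert-butyldimethylsilyl)-N-isopropylcarbamate | COc1cc(OC)c([Si](C)(C)C)c(OC(=O)N(C(C)C)[Si](C)(C)C(C)(C)C)c1 | intermediate (not isolated)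
13 | 3,5-dimethoxy-2-(trimethylsilyl)phenyl N-isopropylcarbamate | COc1cc(OC)c([Si](C)(C)C)c(OC(=O)NC(C)C)c1 | intermediate
14 | 3,5-dimethoxy-2-(trimethylsilyl)phenol | COc1cc(OC)c([Si](C)(C)C)c(O)c1 | intermediate (not isolated)
15 | 3,5-dimethoxy-2-(trimethylsilyl)phenyl trifluoromethanesulfonate | COc1cc(OC)c([Si](C)(C)C)c(OS(=O)(=O)C(F)(F)F)c1 | intermediate
16 | 3,5-dimethoxybenzyne | COC1=CC(OC)=CC#C1 | intermediate (not isolated)
17 | 1-(2-hydroxy-4,6-dimethoxyphenyl)-2-(7-methoxy-2,2-dimethyl-2H-chromen-6-yl)prop-2-en-1-one | C=C(C(=O)c1c(O)cc(OC)cc1OC)c1cc2C=CC(C)(C)Oc2cc1OC | intermediate (not isolated)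
18 | rac-5,7-dimethoxy-3-(7-methoxy-2,2-dimethyl-2H-chromen-6-yl)chroman-4-one | COc1cc(OC)c2c(c1)OCC(c1cc3C=CC(C)(C)Oc3cc1OC)C2=O | intermediate
19 | (3S,4S)-5,7-dimethoxy-3-(7-methoxy-2,2-dimethyl-2H-chromen-6-yl)chroman-4-ol | COc1cc(OC)c2c(c1)OC[C@H](c1cc3C=CC(C)(C)Oc3cc1OC)[C@@H]2O | intermediate
20 | (3S)-5,7-dimethoxy-3-(7-methoxy-2,2-dimethyl-2H-chromen-6-yl)chroman-4-one | COc1cc(OC)c2c(c1)OC[C@H](c1cc3C=CC(C)(C)Oc3cc1OC)C2=O | intermediate
21 | (3S)-5-hydroxy-7-methoxy-3-(7-methoxy-2,2-dimethyl-2H-chromen-6-yl)chroman-4-one | COc1cc(O)c2c(c1)OC[C@H](c1cc3c(cc1OC)OC(C)(C)C=C3)C2=O | target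

Total step count: 10. Longest linear sequence: 7 steps (steps 4, 5, 6, 7, 8, 9, 10; the branch through steps 1, 2, 3 is equally long).

Steps most likely to fail

Step 7. The aryne may be consumed by ene or cycloaddition reactions with the styrene-type double bonds, the O-aryl ester may be protonated before the acyl shift, or the acrylic acid may dimerize at 125 °C. The fallback builds the two bonds one after the other and sets out from ester 7 and phenol 9. Cs2CO3-catalysed oxa-Michael addition of 9 to 7 (MeCN, rt) should give ethyl 3-(3,5-dimethoxyphenoxy)-2-(7-methoxy-2,2-dimethyl-2H-chromen-6-yl)propanoate F1. Hydrolysis with LiOH in THF/H2O at 0 °C, kept cold to hold back retro-Michael loss of the phenoxide, should give 3-(3,5-dimethoxyphenoxy)-2-(7-methoxy-2,2-dimethyl-2H-chromen-6-yl)propanoic acid F2. Intramolecular Friedel–Crafts acylation through the mixed trifluoroacetic anhydride (TFAA, CH2Cl2, 0 °C) onto the symmetric, strongly activated dimethoxyphenoxy ring then closes C4–C4a and comes back to the route at 18.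

Step 10. The Lewis acid may promote enolization at C3 and erode the configuration, or ionize the tertiary allylic C–O bond of the chromene. The fallback moves the demethylation to the racemic stage and makes the last step a mild acetal cleavage; it sets out from 18. BCl3 (or MgI2 etherate) on 18 should give rac-5-hydroxy-7-methoxy-3-(7-methoxy-2,2-dimethyl-2H-chromen-6-yl)chroman-4-one F3, where epimerization does not matter. MOMCl with NaH in DMF should give rac-7-methoxy-5-(methoxymethoxy)-3-(7-methoxy-2,2-dimethyl-2H-chromen-6-yl)chroman-4-one F4. Transfer hydrogenation as in step 8 should give (3S,4S)-7-methoxy-5-(methoxymethoxy)-3-(7-methoxy-2,2-dimethyl-2H-chromen-6-yl)chroman-4-ol F5. Dess–Martin oxidation should give (3S)-7-methoxy-5-(methoxymethoxy)-3-(7-methoxy-2,2-dimethyl-2H-chromen-6-yl)chroman-4-one F6. Brief treatment with catalytic HCl in MeOH at rt should cleave the peri acetal and come back to the route at 21.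

Step 2. Transmetalation of the hindered, electron-poor vinylstannane may be slow against an electron-rich aryl bromide, which opens the way to cine substitution and to polymerization of the acrylate. The fallback replaces the cross-coupling by carbonyl chemistry and sets out from 5. Bromine–lithium exchange (n-BuLi, THF, −78 °C) and addition of the aryllithium to excess diethyl oxalate should give ethyl 2-(7-methoxy-2,2-dimethyl-2H-chromen-6-yl)-2-oxoacetate F7. Wittig methylenation (Ph3PCH3Br, KOt-Bu, THF, 0 °C) comes back to the route at 7.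

Further compounds
F1 | step 7 | ethyl 3-(3,5-dimethoxyphenoxy)-2-(7-methoxy-2,2-dimethyl-2H-chromen-6-yl)propanoate | CCOC(=O)C(COc1cc(OC)cc(OC)c1)c1cc2C=CC(C)(C)Oc2cc1OC
F2 | step 7 | 3-(3,5-dimethoxyphenoxy)-2-(7-methoxy-2,2-dimethyl-2H-chromen-6-yl)propanoic acid | OC(=O)C(COc1cc(OC)cc(OC)c1)c1cc2C=CC(C)(C)Oc2cc1OC
F3 | step 10 | rac-5-hydroxy-7-methoxy-3-(7-methoxy-2,2-dimethyl-2H-chromen-6-yl)chroman-4-one | COc1cc(O)c2c(c1)OCC(c1cc3C=CC(C)(C)Oc3cc1OC)C2=O
F4 | step 10 | rac-7-methoxy-5-(methoxymethoxy)-3-(7-methoxy-2,2-dimethyl-2H-chromen-6-yl)chroman-4-one | COc1cc(OCOC)c2c(c1)OCC(c1cc3C=CC(C)(C)Oc3cc1OC)C2=O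
F5 | step 10 | (3S,4S)-7-methoxy-5-(methoxymethoxy)-3-(7-methoxy-2,2-dimethyl-2H-chromen-6-yl)chroman-4-ol | COc1cc(OCOC)c2c(c1)OC[C@H](c1cc3C=CC(C)(C)Oc3cc1OC)[C@@H]2O
F6 | step 10 | (3S)-7-methoxy-5-(methoxymethoxy)-3-(7-methoxy-2,2-dimethyl-2H-chromen-6-yl)chroman-4-one | COc1cc(OCOC)c2c(c1)OC[C@H](c1cc3C=CC(C)(C)Oc3cc1OC)C2=O
F7 | step 2 | ethyl 2-(7-methoxy-2,2-dimethyl-2H-chromen-6-yl)-2-oxoacetate | CCOC(=O)C(=O)c1cc2C=CC(C)(C)Oc2cc1OC
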